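**Retrosynthetic overview**
1. The 8-O-acyl group is removed first: esterification of the C8 alcohol with silyl-protected 2-(hydroxymethyl)acrylic acid, then global desilylation, leads back to the protected 15-oxy cis-fused 6,12-germacranolide core.
2. The ten-membered ring is opened at C3–C4: a one-pot 9-BBN hydroboration of a terminal C1=C10–C2=C3 diene and B-alkyl Suzuki–Miyaura macrocyclisation onto a C4 iodoalkene; ring order: γ-lactone first, carbocycle second.
3. Enabling feature: the cis-fused γ-butyrolactone (O–C12–C11–C7–C6) holds the C6 arm (C5=C4(I)–C15) and the C7 arm (C8–C9–C10=C1–C2=C3) on one face. The C15–C4≡C5–C6 butyne-1,4-diol unit lets tin, then iodine, be placed on C4 with the ring-E geometry, and a terminal C10≡C1 alkyne gives the E C1=C10 olefin and the diene.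
4. Stereochemistry: one organocatalytic anti-aldol (ynal plus methyl 4-oxobutanoate) sets C6 and C7 and lactonises to the cis lactone; C8 follows by catalyst-controlled propargylation and C11 by substrate-controlled enolate methylation.

Key step: step 9

Remark: germacrane numbering is used for atom labels (C1–C10 ring carbons, C11–C13 lactone side chain, C14 methyl on C10, C15 oxymethyl on C4); the sense of induction of the two organocatalysts is assigned by analogy with the accepted transition-state models.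

Step 1
Reactants: 1 but-2-yne-1,4-diol
Product: 2 4-{[tert-butyl(diphenyl)silyl]oxy}but-2-yn-1-ol
Conditions: tert-butyl(chloro)diphenylsilane (0.33 equiv relative to the diol), imidazole, DMF, 0 °C → rt
Reagents that add atoms: tert-butyl(chloro)diphenylsilane CC(C)(C)[Si](Cl)(c1ccccc1)c1ccccc1
Why: Silyl ether formation; with the symmetric diol in threefold excess the monosilyl ether should dominate and unreacted diol is washed out with water.

Step 2
Reactants: 2 4-{[tert-butyl(diphenyl)silyl]oxy}but-2-yn-1-ol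
Product: 3 4-{[tert-butyl(diphenyl)silyl]oxy}but-2-ynal
Conditions: PhI(OAc)2 (1.1 equiv), TEMPO (10 mol%), CH2Cl2, rt
Reagents that add atoms: none
Why: TEMPO/PhI(OAc)2 oxidation of the primary propargylic alcohol should stop at the ynal under non-basic conditions that spare the silyl ether.

Step 3
Reactants: 3 4-{[tert-butyl(diphenyl)silyl]oxy}but-2-ynal; 4 methyl 4-oxobutanoate
Product: 6 (2S,3R)-2-(3-{[tert-butyl(diphenyl)silyl]oxy}prop-1-yn-1-yl)-5-oxooxolane-3-carbaldehyde, via aldol adduct 5 (not isolated)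
Conditions: (R)-α,α-bis[3,5-bis(trifluoromethyl)phenyl]pyrrolidin-2-ylmethanol (10 mol%), 1,4-dioxane, rt; then PPTS (10 mol%), CH2Cl2, rt
Reagents that add atoms: none
Why: In this diarylprolinol-catalysed enamine cross-aldol reaction only 4 can form an enamine and the non-enolisable ynal 3 is the acceptor, so the hydrogen-bonded transition state should give the anti adduct and set C6 and C7 in one event (the R catalyst is chosen for the 3R,4S adduct by analogy with the proline model), and acid-catalysed lactonisation of the γ-hydroxy ester then closes the γ-lactone, which is cis because the anti relationship places the alkynyl and formyl groups on the same face of the ring.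

Step 4
Reactants: 6 (2S,3R)-2-(3-{[tert-butyl(diphenyl)silyl]oxy}prop-1-yn-1-yl)-5-oxooxolane-3-carbaldehyde; 7 4,4,5,5-tetramethyl-2-(propa-1,2-dien-1-yl)-1,3,2-dioxaborolane
Product: 8 (4S,5S)-5-(3-{[tert-butyl(diphenyl)silyl]oxy}prop-1-yn-1-yl)-4-[(1S)-1-hydroxybut-3-yn-1-yl]oxolan-2-one
Conditions: (S)-3,3′-bis(2,4,6-triisopropylphenyl)-1,1′-binaphthyl-2,2′-diyl hydrogen phosphate (10 mol%), 4 Å MS, toluene, −20 °C; aq. NaHCO3 work-up
Reagents that add atoms: none
Why: Chiral-phosphoric-acid-catalysed allenylboration (propargylation) through a closed six-membered transition state runs under neutral conditions that should spare the epimerisable β-acyloxy aldehyde, and catalyst control (Si-face attack with the S acid) is expected to set C8 as S.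

Step 5
Reactants: 8 (4S,5S)-5-(3-{[tert-butyl(diphenyl)silyl]oxy}prop-1-yn-1-yl)-4-[(1S)-1-hydroxybut-3-yn-1-yl]oxolan-2-one
Product: 9 (4R,5S)-5-(3-{[tert-butyl(diphenyl)silyl]oxy}prop-1-yn-1-yl)-4-[(1S)-1-(triethylsilyloxy)but-3-yn-1-yl]oxolan-2-one
Conditions: chlorotriethylsilane, imidazole, DMF, 0 °C
Reagents that add atoms: chlorotriethylsilane CC[Si](Cl)(CC)CC
Why: Silylation of the secondary alcohol; the O8 silyl ether blocks attack of O8 on C12 (translactonisation) in the basic steps that follow.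

Step 6
Reactants: 9 (4R,5S)-5-(3-{[tert-butyl(diphenyl)silyl]oxy}prop-1-yn-1-yl)-4-[(1S)-1-(triethylsilyloxy)but-3-yn-1-yl]oxolan-2-one
Product: 11 (4R,5S)-5-(3-{[tert-butyl(diphenyl)silyl]oxy}prop-1-yn-1-yl)-4-[(1S,3E)-3-methyl-1-(triethylsilyloxy)hexa-3,5-dien-1-yl]oxolan-2-one, via alkenylalane 10 (not isolated)
Conditions: Me3Al (2.0 equiv), Cp2ZrCl2 (0.25 equiv), CH2Cl2, 0 °C → rt; then bromoethene (5 equiv), Pd(PPh3)4 (5 mol%), ZnCl2 (0.2 equiv), THF, rt
Reagents that add atoms: trimethylaluminium C[Al](C)C; bromoethene C=CBr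
Why: Negishi zirconium-catalysed carboalumination adds methyl (to C10) and aluminium (to C1) syn across the terminal alkyne, which fixes the E C1=C10 olefin while the disubstituted propargylic alkyne is far less reactive, and palladium-catalysed cross-coupling of the alkenylalane with bromoethene with retention should give the diene.

Step 7
Reactants: 11 (4R,5S)-5-(3-{[tert-butyl(diphenyl)silyl]oxy}prop-1-yn-1-yl)-4-[(1S,3E)-3-methyl-1-(triethylsilyloxy)hexa-3,5-dien-1-yl]oxolan-2-one
Product: 13 (3R,4R,5S)-5-(3-{[tert-butyl(diphenyl)silyl]oxy}prop-1-yn-1-yl)-3-methyl-4-[(1S,3E)-3-methyl-1-(triethylsilyloxy)hexa-3,5-dien-1-yl]oxolan-2-one, via lithium enolate 12 (not isolated)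
Conditions: LiN(iPr)2 (1.1 equiv), THF, −78 °C; then MeI (3 equiv), −78 → −40 °C
Reagents that add atoms: iodomethane CI
Why: Alkylation of the kinetic lithium enolate of the γ-lactone with iodomethane should occur anti to the bulky C7 substituent (and to the cis C6 alkynyl group), which sets C11 as R with the methyl trans to C8.

Step 8
Reactants: 13 (3R,4R,5S)-5-(3-{[tert-butyl(diphenyl)silyl]oxy}prop-1-yn-1-yl)-3-methyl-4-[(1S,3E)-3-methyl-1-(triethylsilyloxy)hexa-3,5-dien-1-yl]oxolan-2-one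
Product: 15 (3R,4R,5S)-5-[(1E)-3-{[tert-butyl(diphenyl)silyl]oxy}-2-iodoprop-1-en-1-yl]-3-methyl-4-[(1S,3E)-3-methyl-1-(triethylsilyloxy)hexa-3,5-dien-1-yl]oxolan-2-one, via vinylstannane 14 (not isolated)
Conditions: Bu3SnH (1.2 equiv, slow addition), PdCl2(PPh3)2 (3 mol%), THF, 0 °C; then I2 (1.3 equiv), NaHCO3, CH2Cl2, −40 °C
Reagents that add atoms: iodine [I][I]
Why: Palladium-catalysed syn-hydrostannation is expected to place tin on C4 (the less hindered alkyne carbon, next to the primary silyloxymethyl group) and hydrogen on C5, the oxygen-flanked alkyne reacting faster than the diene, and iododestannylation with retention then gives the E iodoalkene with iodine trans to C6.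

Step 9
Reactants: 15 (3R,4R,5S)-5-[(1E)-3-{[tert-butyl(diphenyl)silyl]oxy}-2-iodoprop-1-en-1-yl]-3-methyl-4-[(1S,3E)-3-methyl-1-(triethylsilyloxy)hexa-3,5-dien-1-yl]oxolan-2-one
Product: 17 (3R,3aR,4S,6E,10Z,11aR)-10-({[tert-butyl(diphenyl)silyl]oxy}methyl)-3,6-dimethyl-4-(triethylsilyloxy)-3a,4,5,8,9,11a-hexahydrocyclodeca[b]furan-2(3H)-one, via alkylborane 16 (not isolated)
Conditions: 9-BBN (1.5 equiv), THF, 0 °C → rt, 3 h; then syringe-pump addition (10 h) to Pd(dppf)Cl2 (15 mol%), AsPh3 (30 mol%), Cs2CO3 (3 equiv), DMF/THF/H2O, 45 °C, final 1 mM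
Reagents that add atoms: none
Why: 9-BBN adds anti-Markovnikov to the monosubstituted C2=C3 end of the 1,3-diene to give the homoallylic B-alkylborane 16 with boron on C3, zerovalent palladium inserts into the C4–I bond, the base-activated borate transfers the primary C3 alkyl group to divalent palladium, and reductive elimination forms the C3–C4 bond. The closest known reaction type is the B-alkyl Suzuki–Miyaura macrocyclisation run directly after in situ 9-BBN hydroboration. The ten-membered carbocycle is closed by an sp3–sp2 coupling between the two ends of one chain through an eleven-membered palladacycle, with the C4=C5 olefin ending inside the ring. No stereocentre is formed; the ring-E geometry of C4=C5 is carried over with retention from the E iodide and that of C1=C10 from the carboalumination, so one operation delivers the complete (1(10)E,4-ring-E) diene lactone core with C15 in place. The step needs hydroboration of C2=C3 in preference to the trisubstituted C1=C10 olefin, the iodoalkene and the lactone carbonyl, which the steric demand of 9-BBN secures, and ring closure in preference to oligomerisation and β-hydride elimination, which the cis-fused lactone (both arms on one face), the two rigid trisubstituted olefins, the wide-bite-angle dppf ligand and slow addition at high dilution secure. The O8 silyl ether prevents translactonisation under carbonate, and any lactone opened by the base recloses on O6 on mildly acidic work-up.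

Step 10
Reactants: 17 (3R,3aR,4S,6E,10Z,11aR)-10-({[tert-butyl(diphenyl)silyl]oxy}methyl)-3,6-dimethyl-4-(triethylsilyloxy)-3a,4,5,8,9,11a-hexahydrocyclodeca[b]furan-2(3H)-one
Product: 18 (3R,3aS,4S,6E,10Z,11aR)-10-({[tert-butyl(diphenyl)silyl]oxy}methyl)-4-hydroxy-3,6-dimethyl-3a,4,5,8,9,11a-hexahydrocyclodeca[b]furan-2(3H)-one
Conditions: PPTS (0.2 equiv), MeOH/CH2Cl2 (1:1), 0 °C → rt
Reagents that add atoms: none
Why: Mild acidic methanolysis should cleave the secondary triethylsilyl ether selectively, the tert-butyldiphenylsilyl ether, the lactone and the 1(10),4-diene being stable to pyridinium p-toluenesulfonate.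

Step 11
Reactants: 19 methyl 2-(hydroxymethyl)prop-2-enoate
Product: 20 methyl 2-({[tert-butyl(dimethyl)silyl]oxy}methyl)prop-2-enoate
Conditions: tert-butyl(chloro)dimethylsilane, imidazole, CH2Cl2, 0 °C → rt
Reagents that add atoms: tert-butyl(chloro)dimethylsilane CC(C)(C)[Si](C)(C)Cl
Why: Standard silylation of the primary allylic alcohol masks the side-chain hydroxyl for the esterification.

Step 12
Reactants: 20 methyl 2-({[tert-butyl(dimethyl)silyl]oxy}methyl)prop-2-enoate
Product: 21 2-({[tert-butyl(dimethyl)silyl]oxy}methyl)prop-2-enoic acid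
Conditions: LiOH·H2O (1.5 equiv), THF/H2O (3:1), 0 °C; then 1 M HCl to pH 4
Reagents that add atoms: lithium hydroxide [Li+].[OH-]
Why: Saponification of the methyl ester at 0 °C, under which the primary silyl ether should survive, followed by careful acidification.

Step 13
Reactants: 18 (3R,3aS,4S,6E,10Z,11aR)-10-({[tert-butyl(diphenyl)silyl]oxy}methyl)-4-hydroxy-3,6-dimethyl-3a,4,5,8,9,11a-hexahydrocyclodeca[b]furan-2(3H)-one; 21 2-({[tert-butyl(dimethyl)silyl]oxy}methyl)prop-2-enoic acid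
Product: 22 (3R,3aS,4S,6E,10Z,11aR)-10-({[tert-butyl(diphenyl)silyl]oxy}methyl)-3,6-dimethyl-2-oxo-2,3,3a,4,5,8,9,11a-octahydrocyclodeca[b]furan-4-yl 2-({[tert-butyl(dimethyl)silyl]oxy}methyl)prop-2-enoate
Conditions: N,N′-dicyclohexylcarbodiimide (1.5 equiv), DMAP (0.2 equiv), CH2Cl2, 0 °C → rt
Reagents that add atoms: none
Why: Steglich esterification (carbodiimide activation, DMAP acyl transfer) acylates the C8 hydroxyl with retention, and 18 is used at once so that the free 8-hydroxyl has little time to attack the lactone carbonyl.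

Step 14
Reactants: 22 (3R,3aS,4S,6E,10Z,11aR)-10-({[tert-butyl(diphenyl)silyl]oxy}methyl)-3,6-dimethyl-2-oxo-2,3,3a,4,5,8,9,11a-octahydrocyclodeca[b]furan-4-yl 2-({[tert-butyl(dimethyl)silyl]oxy}methyl)prop-2-enoate
Product: 23 (3R,3aS,4S,6E,10Z,11aR)-10-(hydroxymethyl)-3,6-dimethyl-2-oxo-2,3,3a,4,5,8,9,11a-octahydrocyclodeca[b]furan-4-yl 2-(hydroxymethyl)prop-2-enoate
Conditions: HF·pyridine, pyridine, THF, 0 °C → rt
Reagents that add atoms: none
Why: Fluoride-mediated desilylation with pyridine-buffered HF·pyridine should remove both primary allylic silyl ethers without harming the acrylate, the lactone or the acid-sensitive 1(10),4-diene.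

**Compound list**
1 | but-2-yne-1,4-diol | OCC#CCO | starting material
2 | 4-{[tert-butyl(diphenyl)silyl]oxy}but-2-yn-1-ol | OCC#CCO[Si](c1ccccc1)(c1ccccc1)C(C)(C)C | intermediate
3 | 4-{[tert-butyl(diphenyl)silyl]oxy}but-2-ynal | O=CC#CCO[Si](c1ccccc1)(c1ccccc1)C(C)(C)C | intermediate
4 | methyl 4-oxobutanoate | COC(=O)CCC=O | starting material
5 | methyl (3R,4S)-7-{[tert-butyl(diphenyl)silyl]oxy}-3-formyl-4-hydroxyhept-5-ynoate (anti aldol adduct) | COC(=O)C[C@@H](C=O)[C@H](O)C#CCO[Si](c1ccccc1)(c1ccccc1)C(C)(C)C | intermediate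
6 | (2S,3R)-2-(3-{[tert-butyl(diphenyl)silyl]oxy}prop-1-yn-1-yl)-5-oxooxolane-3-carbaldehyde (cis lactone aldehyde) | CC(C)(C)[Si](c1ccccc1)(c1ccccc1)OCC#C[C@H]2OC(=O)C[C@H]2C=O | intermediate
7 | 4,4,5,5-tetramethyl-2-(propa-1,2-dien-1-yl)-1,3,2-dioxaborolane (allenylboronic acid pinacol ester) | C=C=CB1OC(C)(C)C(C)(C)O1 | starting material
8 | (4S,5S)-5-(3-{[tert-butyl(diphenyl)silyl]oxy}prop-1-yn-1-yl)-4-[(1S)-1-hydroxybut-3-yn-1-yl]oxolan-2-one | CC(C)(C)[Si](c1ccccc1)(c1ccccc1)OCC#C[C@H]2OC(=O)C[C@H]2[C@@H](O)CC#C | intermediate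
9 | (4R,5S)-5-(3-{[tert-butyl(diphenyl)silyl]oxy}prop-1-yn-1-yl)-4-[(1S)-1-(triethylsilyloxy)but-3-yn-1-yl]oxolan-2-one | CC(C)(C)[Si](c1ccccc1)(c1ccccc1)OCC#C[C@H]2OC(=O)C[C@H]2[C@@H](O[Si](CC)(CC)CC)CC#C | intermediate
10 | (4R,5S)-5-(3-{[tert-butyl(diphenyl)silyl]oxy}prop-1-yn-1-yl)-4-[(1S,3E)-4-(dimethylalumanyl)-3-methyl-1-(triethylsilyloxy)but-3-en-1-yl]oxolan-2-one (alkenylalane) | CC(C)(C)[Si](c1ccccc1)(c1ccccc1)OCC#C[C@H]2OC(=O)C[C@H]2[C@@H](O[Si](CC)(CC)CC)C/C(C)=C/[Al](C)C | intermediate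
11 | (4R,5S)-5-(3-{[tert-butyl(diphenyl)silyl]oxy}prop-1-yn-1-yl)-4-[(1S,3E)-3-methyl-1-(triethylsilyloxy)hexa-3,5-dien-1-yl]oxolan-2-one | CC(C)(C)[Si](c1ccccc1)(c1ccccc1)OCC#C[C@H]2OC(=O)C[C@H]2[C@@H](O[Si](CC)(CC)CC)C/C(C)=C/C=C | intermediate
12 | lithium (4R,5S)-5-(3-{[tert-butyl(diphenyl)silyl]oxy}prop-1-yn-1-yl)-4-[(1S,3E)-3-methyl-1-(triethylsilyloxy)hexa-3,5-dien-1-yl]-4,5-dihydrofuran-2-olate (lithium enolate) | CC(C)(C)[Si](c1ccccc1)(c1ccccc1)OCC#C[C@H]2OC(O[Li])=C[C@H]2[C@@H](O[Si](CC)(CC)CC)C/C(C)=C/C=C | intermediate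
13 | (3R,4R,5S)-5-(3-{[tert-butyl(diphenyl)silyl]oxy}prop-1-yn-1-yl)-3-methyl-4-[(1S,3E)-3-methyl-1-(triethylsilyloxy)hexa-3,5-dien-1-yl]oxolan-2-one | CC(C)(C)[Si](c1ccccc1)(c1ccccc1)OCC#C[C@H]2OC(=O)[C@H](C)[C@H]2[C@@H](O[Si](CC)(CC)CC)C/C(C)=C/C=C | intermediate
14 | (3R,4R,5S)-5-[(1E)-3-{[tert-butyl(diphenyl)silyl]oxy}-2-(tributylstannyl)prop-1-en-1-yl]-3-methyl-4-[(1S,3E)-3-methyl-1-(triethylsilyloxy)hexa-3,5-dien-1-yl]oxolan-2-one (vinylstannane) | CCCC[Sn](CCCC)(CCCC)/C(CO[Si](c1ccccc1)(c1ccccc1)C(C)(C)C)=C/[C@H]2OC(=O)[C@H](C)[C@H]2[C@@H](O[Si](CC)(CC)CC)C/C(C)=C/C=C | intermediate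
15 | (3R,4R,5S)-5-[(1E)-3-{[tert-butyl(diphenyl)silyl]oxy}-2-iodoprop-1-en-1-yl]-3-methyl-4-[(1S,3E)-3-methyl-1-(triethylsilyloxy)hexa-3,5-dien-1-yl]oxolan-2-one | I/C(CO[Si](c1ccccc1)(c1ccccc1)C(C)(C)C)=C/[C@H]2OC(=O)[C@H](C)[C@H]2[C@@H](O[Si](CC)(CC)CC)C/C(C)=C/C=C | intermediate
16 | (3R,4R,5S)-4-[(1S,3E)-6-(9-borabicyclo[3.3.1]nonan-9-yl)-3-methyl-1-(triethylsilyloxy)hex-3-en-1-yl]-5-[(1E)-3-{[tert-butyl(diphenyl)silyl]oxy}-2-iodoprop-1-en-1-yl]-3-methyloxolan-2-one (alkylborane) | I/C(CO[Si](c1ccccc1)(c1ccccc1)C(C)(C)C)=C/[C@H]2OC(=O)[C@H](C)[C@H]2[C@@H](O[Si](CC)(CC)CC)C/C(C)=C/CCB3C4CCCC3CCC4 | intermediate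
17 | (3R,3aR,4S,6E,10Z,11aR)-10-({[tert-butyl(diphenyl)silyl]oxy}methyl)-3,6-dimethyl-4-(triethylsilyloxy)-3a,4,5,8,9,11a-hexahydrocyclodeca[b]furan-2(3H)-one | CC[Si](CC)(CC)O[C@H]1C/C(C)=C/CC/C(CO[Si](c3ccccc3)(c3ccccc3)C(C)(C)C)=C/[C@H]2OC(=O)[C@H](C)[C@@H]12 | intermediate
18 | (3R,3aS,4S,6E,10Z,11aR)-10-({[tert-butyl(diphenyl)silyl]oxy}methyl)-4-hydroxy-3,6-dimethyl-3a,4,5,8,9,11a-hexahydrocyclodeca[b]furan-2(3H)-one | O[C@H]1C/C(C)=C/CC/C(CO[Si](c3ccccc3)(c3ccccc3)C(C)(C)C)=C/[C@H]2OC(=O)[C@H](C)[C@@H]12 | intermediate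
19 | methyl 2-(hydroxymethyl)prop-2-enoate | C=C(CO)C(=O)OC | starting material
20 | methyl 2-({[tert-butyl(dimethyl)silyl]oxy}methyl)prop-2-enoate | C=C(CO[Si](C)(C)C(C)(C)C)C(=O)OC | intermediate
21 | 2-({[tert-butyl(dimethyl)silyl]oxy}methyl)prop-2-enoic acid | C=C(CO[Si](C)(C)C(C)(C)C)C(=O)O | intermediate
22 | (3R,3aS,4S,6E,10Z,11aR)-10-({[tert-butyl(diphenyl)silyl]oxy}methyl)-3,6-dimethyl-2-oxo-2,3,3a,4,5,8,9,11a-octahydrocyclodeca[b]furan-4-yl 2-({[tert-butyl(dimethyl)silyl]oxy}methyl)prop-2-enoate | C=C(CO[Si](C)(C)C(C)(C)C)C(=O)O[C@H]1C/C(C)=C/CC/C(CO[Si](c3ccccc3)(c3ccccc3)C(C)(C)C)=C/[C@H]2OC(=O)[C@H](C)[C@@H]12 | intermediate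
23 | (3R,3aS,4S,6E,10Z,11aR)-10-(hydroxymethyl)-3,6-dimethyl-2-oxo-2,3,3a,4,5,8,9,11a-octahydrocyclodeca[b]furan-4-yl 2-(hydroxymethyl)prop-2-enoate (CNP0167163.2) | C=C(CO)C(=O)O[C@H]1C/C(C)=C/CC/C(CO)=C/[C@H]2OC(=O)[C@H](C)[C@@H]12 | target

**Step count**
Total: 14 steps (12 in the main line, 2 for acid 21). Longest linear sequence: 12 steps (steps 1–10, 13, 14).

**Steps most likely to fail**

Step 9 (macrocyclisation). What may go wrong: intermolecular coupling to oligomers, β-hydride elimination or protodeboronation may outrun the slow transmetalation and closure of the strained ten-membered ring. The fallback sets out from 15 and comes back at 17; it separates the making of the C3 nucleophile from the ring closure and changes the metal. Hydroboration of 15 with 9-BBN (through 16) followed by oxidative work-up with NaBO3·4H2O should give the primary alcohol (3R,4R,5S)-5-[(1E)-3-{[tert-butyl(diphenyl)silyl]oxy}-2-iodoprop-1-en-1-yl]-4-[(1S,3E)-6-hydroxy-3-methyl-1-(triethylsilyloxy)hex-3-en-1-yl]-3-methyloxolan-2-one F1. Iodine, PPh3 and imidazole should convert it into the primary iodide, the 6-iodohex-3-enyl analogue F2. Zinc dust (activated with 1,2-dibromoethane and chlorotrimethylsilane, THF, 30 °C) inserts into the alkyl C–I bond only and gives the alkylzinc iodide F3. Slow addition of its solution to Pd(dppf)Cl2 in THF/N-methylpyrrolidone at 50 °C (intramolecular Negishi coupling at high dilution) should give 17.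

Step 4 (propargylation). What may go wrong: poor facial selectivity, because the catalyst must override the inherent bias of the α-branched aldehyde, together with epimerisation at C7 or β-elimination of the lactone carboxylate if the addition is slow. The fallback sets out from 6 and comes back at 8; it sets C8 by ketone reduction instead of by C–C bond formation. Barbier propargylation of 6 (propargyl bromide, Zn dust, THF/sat. aq. NH4Cl, 0 °C) is expected to follow the substrate bias and give mainly the C8-epimeric alcohol (4S,5S)-5-(3-{[tert-butyl(diphenyl)silyl]oxy}prop-1-yn-1-yl)-4-[(1R)-1-hydroxybut-3-yn-1-yl]oxolan-2-one F4. Dess–Martin periodinane buffered with NaHCO3 should oxidise the epimer mixture to the ketone (4R,5S)-4-(but-3-ynoyl)-5-(3-{[tert-butyl(diphenyl)silyl]oxy}prop-1-yn-1-yl)oxolan-2-one F5. Reduction with (R)-2-methyl-CBS-oxazaborolidine and catecholborane at −78 °C, a hydride delivery in the sense favoured by both the Felkin model and the reagent, should then give 8.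

Step 3 (aldol and lactonisation). What may go wrong: self-aldol of the donor, conjugate addition of the amine catalyst to the ynal, and dehydration or epimerisation at C7 during lactonisation. The fallback sets out from 3 and comes back at 6; it replaces the enamine aldol by an allylboration. Cross-metathesis of methyl but-3-enoate with allylboronic acid pinacol ester (second-generation Grubbs catalyst, RuCl2(H2IMes)(PCy3)(=CHPh), CH2Cl2, 40 °C) should give the allylboronate methyl (3E)-5-(4,4,5,5-tetramethyl-1,3,2-dioxaborolan-2-yl)pent-3-enoate F6. Its addition to 3, catalysed by the S phosphoric acid of step 4 through a chair transition state, should give the anti hydroxy ester methyl (3S,4S)-7-{[tert-butyl(diphenyl)silyl]oxy}-3-ethenyl-4-hydroxyhept-5-ynoate F7, which lactonises with PPTS to the cis vinyl lactone (4S,5S)-5-(3-{[tert-butyl(diphenyl)silyl]oxy}prop-1-yn-1-yl)-4-ethenyloxolan-2-one F8. Ozonolysis of the vinyl group (O3, CH2Cl2, −78 °C, Sudan red end point; then Me2S), which reacts far faster than the internal alkyne, should give 6.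

Further compounds
F1 | step 9 | (3R,4R,5S)-5-[(1E)-3-{[tert-butyl(diphenyl)silyl]oxy}-2-iodoprop-1-en-1-yl]-4-[(1S,3E)-6-hydroxy-3-methyl-1-(triethylsilyloxy)hex-3-en-1-yl]-3-methyloxolan-2-one | I/C(CO[Si](c1ccccc1)(c1ccccc1)C(C)(C)C)=C/[C@H]2OC(=O)[C@H](C)[C@H]2[C@@H](O[Si](CC)(CC)CC)C/C(C)=C/CCO
F2 | step 9 | (3R,4R,5S)-5-[(1E)-3-{[tert-butyl(diphenyl)silyl]oxy}-2-iodoprop-1-en-1-yl]-4-[(1S,3E)-6-iodo-3-methyl-1-(triethylsilyloxy)hex-3-en-1-yl]-3-methyloxolan-2-one | I/C(CO[Si](c1ccccc1)(c1ccccc1)C(C)(C)C)=C/[C@H]2OC(=O)[C@H](C)[C@H]2[C@@H](O[Si](CC)(CC)CC)C/C(C)=C/CCI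
F3 | step 9 | alkylzinc iodide formed from F2 by zinc insertion at C3 | I/C(CO[Si](c1ccccc1)(c1ccccc1)C(C)(C)C)=C/[C@H]2OC(=O)[C@H](C)[C@H]2[C@@H](O[Si](CC)(CC)CC)C/C(C)=C/CC[Zn]I
F4 | step 4 | (4S,5S)-5-(3-{[tert-butyl(diphenyl)silyl]oxy}prop-1-yn-1-yl)-4-[(1R)-1-hydroxybut-3-yn-1-yl]oxolan-2-one | CC(C)(C)[Si](c1ccccc1)(c1ccccc1)OCC#C[C@H]2OC(=O)C[C@H]2[C@H](O)CC#C
F5 | step 4 | (4R,5S)-4-(but-3-ynoyl)-5-(3-{[tert-butyl(diphenyl)silyl]oxy}prop-1-yn-1-yl)oxolan-2-one | CC(C)(C)[Si](c1ccccc1)(c1ccccc1)OCC#C[C@H]2OC(=O)C[C@H]2C(=O)CC#C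
F6 | step 3 | methyl (3E)-5-(4,4,5,5-tetramethyl-1,3,2-dioxaborolan-2-yl)pent-3-enoate | COC(=O)C/C=C/CB1OC(C)(C)C(C)(C)O1
F7 | step 3 | methyl (3S,4S)-7-{[tert-butyl(diphenyl)silyl]oxy}-3-ethenyl-4-hydroxyhept-5-ynoate | COC(=O)C[C@@H](C=C)[C@H](O)C#CCO[Si](c1ccccc1)(c1ccccc1)C(C)(C)C
F8 | step 3 | (4S,5S)-5-(3-{[tert-butyl(diphenyl)silyl]oxy}prop-1-yn-1-yl)-4-ethenyloxolan-2-one | CC(C)(C)[Si](c1ccccc1)(c1ccccc1)OCC#C[C@H]2OC(=O)C[C@H]2C=C
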